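**Retrosynthetic overview**
1. Feature: C3 of the pyranone (ring C) carries ring B through the C3–C1' bond. With O1–C2 opened, C3 is the alpha carbon and C2 the aminomethine carbon of an o-hydroxyaryl enaminone, so C3–C1' can be made by C–H functionalisation with no halogen or boron at C3.
2. The O7–MOM bond is cut last. The key disconnection cuts C3–C1' and O1–C2, giving the ring-A enaminone and 4-diazocyclohexa-2,5-dienone, whose rhodium quinoid carbene acts as a 4-hydroxyphenyl cation equivalent.
3. The enaminone comes from 3,5-diprenyl-4-O-MOM-2-hydroxyacetophenone and DMF dimethyl acetal. Both prenyl groups come from a regiodefined 3,5-diiodide by twofold Stille coupling, chosen over direct phenoxide C-alkylation, which scatters over C3, C5 and oxygen.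
4. The diazide comes from 4-aminophenol through its diazonium tetrafluoroborate.
5. Ring order: rings A and B are bought as arenes, and ring C is the only ring formed, in the key step.

Key step: step 7

Assumption: tributyl(3-methylbut-2-enyl)stannane is taken as a commercial reagent. The target has no stereocentre, and the only stereochemical element in the route is the E geometry of enaminone 7.

**Step 1**
Reactants: 1 2,4-dihydroxyacetophenone
Product: 2 1-(2,4-dihydroxy-3,5-diiodophenyl)ethanone
Conditions: NIS (2.1 equiv), TFA (10 mol %), MeCN, 0 °C to rt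
Reagents that add atoms: N-iodosuccinimide, O=C1CCC(=O)N1I
Why: Electrophilic aromatic iodination, in which C3 and C5 are each ortho/para to both hydroxyl groups while C6 is meta to both, so two equivalents of NIS should stop at the 3,5-diiodide.

**Step 2**
Reactants: 2 1-(2,4-dihydroxy-3,5-diiodophenyl)ethanone
Product: 3 1-[2-hydroxy-3,5-diiodo-4-(methoxymethoxy)phenyl]ethanone
Conditions: MOMCl (1.15 equiv), K2CO3 (1.5 equiv), acetone, 0 °C to rt
Reagents that add atoms: chloromethyl methyl ether, COCCl
Why: Williamson-type O-alkylation, in which the C4 hydroxyl (para to the acetyl group, flanked by two iodines) is the more acidic and is ionised by K2CO3, whereas the C2 hydroxyl is held in a hydrogen bond to the ketone and stays free for the later ring closure.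

**Step 3**
Reactants: 3 1-[2-hydroxy-3,5-diiodo-4-(methoxymethoxy)phenyl]ethanone; 4 tributyl(3-methylbut-2-enyl)stannane
Product: 5 1-[2-hydroxy-4-(methoxymethoxy)-3,5-bis(3-methylbut-2-enyl)phenyl]ethanone
Conditions: 4 (2.6 equiv), Pd(PPh3)4 (10 mol %), DMF (degassed), 95 °C
Reagents that add atoms: tributyl(3-methylbut-2-enyl)stannane 4, CCCC[Sn](CCCC)(CCCC)CC=C(C)C
Why: Twofold Migita–Kosugi–Stille allylation, in which zerovalent palladium inserts into each carbon–iodine bond and, after transmetalation, reductive elimination at the unsubstituted prenyl terminus should give the linear 3-methylbut-2-enyl groups under neutral conditions that spare ketone, chelated phenol and MOM ether.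

**Step 4**
Reactants: 5 1-[2-hydroxy-4-(methoxymethoxy)-3,5-bis(3-methylbut-2-enyl)phenyl]ethanone; 6 N,N-dimethylformamide dimethyl acetal
Product: 7 (E)-3-(dimethylamino)-1-[2-hydroxy-4-(methoxymethoxy)-3,5-bis(3-methylbut-2-enyl)phenyl]prop-2-en-1-one
Conditions: 6 (2.5 equiv), toluene, 90 °C
Reagents that add atoms: N,N-dimethylformamide dimethyl acetal 6, COC(OC)N(C)C
Why: Amide acetal condensation of a methyl ketone (enaminone formation), in which the acetyl CH3 is the only acidic C–H site, the push–pull product settles as the E isomer, the chelated C2 phenol resists O-methylation and the C4 oxygen is masked.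

**Step 5**
Reactants: 8 4-aminophenol
Product: 9 4-hydroxybenzenediazonium tetrafluoroborate
Conditions: NaNO2 (1.05 equiv), 48% aq HBF4 (2.5 equiv), H2O, 0 °C; filter, wash with cold Et2O
Reagents that add atoms: sodium nitrite, [Na+].[O-]N=O; tetrafluoroboric acid, [H+].F[B-](F)(F)F
Why: Diazotisation of a primary arylamine, with the tetrafluoroborate counter-ion giving a salt that precipitates and can be filtered and kept cold.

**Step 6**
Reactants: 9 4-hydroxybenzenediazonium tetrafluoroborate
Product: 10 4-diazocyclohexa-2,5-dien-1-one
Conditions: K2CO3 (powdered, 1.1 equiv), MeCN, 0 °C, dark; filter, concentrate below 20 °C, take up in DCE and use at once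
Reagents that add atoms: none
Why: Simple acid–base reaction, since the phenol of the diazonium cation is strongly acidic (pKa near 3.5) and a weak solid base removes the proton, leaving the neutral quinone diazide in solution while the potassium salts are filtered off.

**Step 7**
Reactants: 7 (E)-3-(dimethylamino)-1-[2-hydroxy-4-(methoxymethoxy)-3,5-bis(3-methylbut-2-enyl)phenyl]prop-2-en-1-one; 10 4-diazocyclohexa-2,5-dien-1-one
Product: 12 4'-hydroxy-7-(methoxymethoxy)-6,8-diprenylisoflavone, via 2-(dimethylamino)isoflavanone 11 (not isolated)
Conditions: Rh2(OAc)4 (2 mol %), 4 Å MS, DCE, 40 °C, 10 (1.5 equiv in DCE) added over 3 h, dark, N2 sweep; then AcOH (2 equiv), 60 °C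
Reagents that add atoms: none
Why: Proposed new method: Rh2(OAc)4, a complex of divalent rhodium, expels N2 from 10 to give an electrophilic quinoid carbene; the alpha carbon of the vinylogous amide 7 adds to the carbene carbon (C3–C1' bond), and release of the metal turns the dienone directly into an aromatic 4-oxidophenyl ring, so ring B arrives with its oxygen para and unprotected. The iminium carbon left behind (future C2) is captured by the ring-A hydroxyl to give aminal 11, a 6-exo-trig closure because the C=N+ bond lies outside the forming ring C; if proton transfer first restores a neutral alpha-aryl enaminone, the same O1–C2 bond forms by 6-endo-trig oxa-Michael addition, and both modes are favoured. E1cB loss of dimethylamine from 11, driven to completion by the AcOH chase, gives the aromatic pyranone, and since both sp3 centres of 11 are erased the step sets no stereocentre. The closest known reaction types are the domino alpha-C–H functionalisation/chromone annulation of o-hydroxyaryl enaminones with electrophiles and diazo-derived carbenes, the rhodium-catalysed C–H arylation of electron-rich pi systems with quinone diazides, and the spontaneous closure of alpha-aryl enaminones in the deoxybenzoin/amide acetal isoflavone synthesis; only their combination is untested. The step needs chemoselectivity for the enaminone alpha carbon over the two trisubstituted prenyl alkenes (cyclopropanation), the O–H bonds (insertion) and uncatalysed coupling at the terminal nitrogen of 10. The push–pull enaminone is by far the strongest carbon nucleophile in 7, its phenol is tied into a hydrogen bond with the ketone, and slow addition of 10 under a nitrogen sweep keeps carbene, free diazide and liberated amine at low concentration.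

**Step 8**
Reactants: 12 4'-hydroxy-7-(methoxymethoxy)-6,8-diprenylisoflavone
Product: 13 7,4'-dihydroxy-6,8-diprenylisoflavone (CNP0238765.0)
Conditions: HCl in MeOH (about 1 mol/L), 0 °C to rt, quenched with NaHCO3 as soon as 12 is consumed
Reagents that add atoms: none
Why: Acid-catalysed acetal exchange (MOM cleavage) with methanol as acceptor, run dilute and cold so that protonation of the acetal outruns protonation of the prenyl alkenes, which would otherwise let the freed C7 hydroxyl close a chroman.

**Compound list**
1 | 2,4-dihydroxyacetophenone | CC(=O)c1ccc(O)cc1O | starting material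
2 | 1-(2,4-dihydroxy-3,5-diiodophenyl)ethanone | CC(=O)c1cc(I)c(O)c(I)c1O | intermediate
3 | 1-[2-hydroxy-3,5-diiodo-4-(methoxymethoxy)phenyl]ethanone | CC(=O)c1cc(I)c(OCOC)c(I)c1O | intermediate
4 | tributyl(3-methylbut-2-enyl)stannane | CCCC[Sn](CCCC)(CCCC)CC=C(C)C | starting material
5 | 1-[2-hydroxy-4-(methoxymethoxy)-3,5-bis(3-methylbut-2-enyl)phenyl]ethanone | CC(=O)c1cc(CC=C(C)C)c(OCOC)c(CC=C(C)C)c1O | intermediate
6 | N,N-dimethylformamide dimethyl acetal | COC(OC)N(C)C | starting material
7 | (E)-3-(dimethylamino)-1-[2-hydroxy-4-(methoxymethoxy)-3,5-bis(3-methylbut-2-enyl)phenyl]prop-2-en-1-one | CN(C)/C=C/C(=O)c1cc(CC=C(C)C)c(OCOC)c(CC=C(C)C)c1O | intermediate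
8 | 4-aminophenol | Nc1ccc(O)cc1 | starting material
9 | 4-hydroxybenzenediazonium tetrafluoroborate | Oc1ccc([N+]#N)cc1.F[B-](F)(F)F | intermediate
10 | 4-diazocyclohexa-2,5-dien-1-one | [N-]=[N+]=C1C=CC(=O)C=C1 | intermediate
11 | 2-(dimethylamino)-3-(4-hydroxyphenyl)-7-(methoxymethoxy)-6,8-bis(3-methylbut-2-enyl)chroman-4-one (not isolated; C2 and C3 unassigned, both erased on elimination) | CN(C)C1Oc2c(CC=C(C)C)c(OCOC)c(CC=C(C)C)cc2C(=O)C1c1ccc(O)cc1 | intermediate
12 | 4'-hydroxy-7-(methoxymethoxy)-6,8-diprenylisoflavone | CC(C)=CCc1cc2c(=O)c(-c3ccc(O)cc3)coc2c(CC=C(C)C)c1OCOC | intermediate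
13 | 7,4'-dihydroxy-6,8-diprenylisoflavone (CNP0238765.0, no stereocentre) | CC(C)=CCc1cc2c(=O)c(-c3ccc(O)cc3)coc2c(CC=C(C)C)c1O | target

**Total step count:** 8
**Longest linear sequence:** 6 (steps 1, 2, 3, 4, 7, 8). Steps 5 and 6 form the convergent branch.

**Steps most likely to fail**

1. **Step 7 (new method).**
   - Risk: The carbene may be diverted to the prenyl alkenes (cyclopropanation) or to O–H insertion into the newly formed ring-B phenol. The dirhodium catalyst may be slowed by the liberated dimethylamine. The diazide may also be consumed by uncatalysed coupling at its terminal nitrogen with the enaminone or the amine.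
   - Fallback (known chemistry, sets out from 7, returns at 12): Iodine-induced cyclisation of the enaminone (I2, 1.05 equiv, CHCl3, 0 °C to rt) keeps the halogen limiting so that the far more nucleophilic alpha carbon takes it ahead of the alkenes. This gives 3-iodo-7-(methoxymethoxy)-6,8-diprenylchromen-4-one F1. Suzuki–Miyaura coupling of F1 with 4-hydroxyphenylboronic acid (PdCl2(dppf), Na2CO3, DME/H2O, 80 °C) then forms C3–C1' and delivers 12.

2. **Step 3.**
   - Risk: Coupling may occur at the substituted prenyl terminus, giving 1,1-dimethylallyl groups. Oxidative addition at the doubly flanked C3 iodide may be sluggish and lead to protodeiodination. The stannane may be lost by protonolysis with the phenol.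
   - Fallback (sets out from 1, returns at 5): The prenyl groups are built without any aryl–metal step.
     - Exhaustive O-allylation of 1 (allyl bromide, K2CO3, DMF, 60 °C) gives 2,4-bis(allyloxy)acetophenone F2.
     - Heating in N,N-diethylaniline at about 200 °C triggers two aromatic Claisen rearrangements that converge on 3,5-diallyl-2,4-dihydroxyacetophenone F3. The C2 allyl group can reach only C3 directly or C5 by the para variant, and the C4 allyl group takes whichever of C3 and C5 is left.
     - MOMCl/K2CO3 as in step 2 gives 1-[3,5-diallyl-2-hydroxy-4-(methoxymethoxy)phenyl]ethanone F4.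
     - Twofold cross metathesis with 2-methyl-2-butene (second-generation Grubbs catalyst RuCl2(H2IMes)(PCy3)(=CHPh), CH2Cl2, 40 °C) converts both allyl groups into prenyl groups and delivers 5.

3. **Step 8.**
   - Risk: Acid may induce addition of the liberated C7 hydroxyl to a neighbouring prenyl alkene (2,2-dimethylchroman closure). HCl or methanol may also add to the alkenes before the acetal is fully cleaved.
   - Fallback (sets out from 2, returns at 13): The C7 oxygen is carried as a fluoride-labile SEM acetal, so no acid ever meets the ortho-prenylphenol.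
     - SEMCl/K2CO3 on 2 gives 1-[2-hydroxy-3,5-diiodo-4-{[2-(trimethylsilyl)ethoxy]methoxy}phenyl]ethanone F5.
     - The conditions of steps 3 and 4 give the SEM diprenyl ketone F6 and the SEM enaminone F7.
     - The conditions of step 7 lead through the SEM aminal F8 (not isolated) to 4'-hydroxy-6,8-diprenyl-7-{[2-(trimethylsilyl)ethoxy]methoxy}isoflavone F9.
     - TBAF in THF/DMPU at 60 °C fragments the silylethyl acetal and gives 13 after neutral work-up.

**Further compounds**
F1 | step 7 | 3-iodo-7-(methoxymethoxy)-6,8-diprenylchromen-4-one | CC(C)=CCc1cc2c(=O)c(I)coc2c(CC=C(C)C)c1OCOC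
F2 | step 3 | 2,4-bis(allyloxy)acetophenone | CC(=O)c1ccc(OCC=C)cc1OCC=C
F3 | step 3 | 3,5-diallyl-2,4-dihydroxyacetophenone | CC(=O)c1cc(CC=C)c(O)c(CC=C)c1O
F4 | step 3 | 1-[3,5-diallyl-2-hydroxy-4-(methoxymethoxy)phenyl]ethanone | CC(=O)c1cc(CC=C)c(OCOC)c(CC=C)c1O
F5 | step 8 | 1-[2-hydroxy-3,5-diiodo-4-{[2-(trimethylsilyl)ethoxy]methoxy}phenyl]ethanone | CC(=O)c1cc(I)c(OCOCC[Si](C)(C)C)c(I)c1O
F6 | step 8 | 1-[2-hydroxy-3,5-bis(3-methylbut-2-enyl)-4-{[2-(trimethylsilyl)ethoxy]methoxy}phenyl]ethanone | CC(=O)c1cc(CC=C(C)C)c(OCOCC[Si](C)(C)C)c(CC=C(C)C)c1O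
F7 | step 8 | (E)-3-(dimethylamino)-1-[2-hydroxy-3,5-bis(3-methylbut-2-enyl)-4-{[2-(trimethylsilyl)ethoxy]methoxy}phenyl]prop-2-en-1-one | CN(C)/C=C/C(=O)c1cc(CC=C(C)C)c(OCOCC[Si](C)(C)C)c(CC=C(C)C)c1O
F8 | step 8 | 2-(dimethylamino)-3-(4-hydroxyphenyl)-6,8-bis(3-methylbut-2-enyl)-7-{[2-(trimethylsilyl)ethoxy]methoxy}chroman-4-one (not isolated) | CN(C)C1Oc2c(CC=C(C)C)c(OCOCC[Si](C)(C)C)c(CC=C(C)C)cc2C(=O)C1c1ccc(O)cc1
F9 | step 8 | 4'-hydroxy-6,8-diprenyl-7-{[2-(trimethylsilyl)ethoxy]methoxy}isoflavone | CC(C)=CCc1cc2c(=O)c(-c3ccc(O)cc3)coc2c(CC=C(C)C)c1OCOCC[Si](C)(C)C
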